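**Plan**
1. Retrosynthesis: the C2–Br and C3–Br bonds are cut first (electrophilic bromination of 7-bromoindole), then the C2=C3 double bond is taken back to the indoline and N1 is capped as a Boc carbamate.
2. Enabling feature: the benzo ring carries N1 (on C7a) and bromine (on C7) on adjacent carbons, and the next carbon, C3a, holds the C3–C2 chain that ends in N1. An aryne spanning C7–C7a can therefore take N1 from that chain at C7a and bromine at C7, so N1–C7a and C7–Br are cut together.
3. This leads back to tert-butyl [2-(2-fluorophenyl)ethyl]carbamate, one step from commercial 2-(2-fluorophenyl)ethylamine.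
4. Forward: the benzene ring is bought; the five-membered nitrogen ring is the only ring formed and closes in step 2, in the same flask as the C7 bromination; Boc removal, dehydrogenation and C3/C2 dibromination follow.
5. Boc is chosen on nitrogen because it offers the C7 aryllithium neither an alkene nor an allylic C–H, and its carbonyl holds that lithium by chelation.
6. Stereochemistry: the target and every intermediate are achiral, so nothing has to be set.

Key step: step 2

Atom labels (N1, C2, C3, C3a, C7, C7a) are those of the final indole and are used for the same atoms in every intermediate.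

**Step 1**
Reactants: 1 2-(2-fluorophenyl)ethylamine; 2 di-tert-butyl dicarbonate
Product: 3 tert-butyl N-[2-(2-fluorophenyl)ethyl]carbamate
Conditions: Boc2O (1.05 equiv), CH2Cl2, 0 °C → rt
Reagents that add atoms: di-tert-butyl dicarbonate, CC(C)(C)OC(=O)OC(=O)OC(C)(C)C
Why: Carbamate formation from a primary aliphatic amine and Boc2O (N-acylation) is fast and clean, the aryl fluoride is untouched, and the product keeps exactly one N–H for the nitrogen nucleophile of step 2.

**Step 2**
Reactants: 3 tert-butyl N-[2-(2-fluorophenyl)ethyl]carbamate; 4 1,2-dibromotetrachloroethane
Product: 8 tert-butyl 7-bromoindoline-1-carboxylate, via dilithiated carbamate 5 (not isolated), via aryne 6 (not isolated), via 7-lithioindoline carbamate 7 (not isolated)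
Conditions: sec-BuLi (2.1 equiv), THF (0.05 M), −78 °C, 2 h; −78 → −40 °C, 30 min; −78 °C, then BrCl2C–CCl2Br (1.5 equiv), THF, −78 °C → rt
Reagents that add atoms: 1,2-dibromotetrachloroethane, BrC(Cl)(Cl)C(Cl)(Cl)Br
Why: sec-BuLi first deprotonates the carbamate nitrogen and then metalates C7, the one ring carbon next to fluorine that bears hydrogen (fluorine-directed ortho-lithiation), giving 5, which on warming past about −50 °C loses LiF to aryne 6 with its triple bond between C7a and C7. The lithium carbamate nitrogen, held two carbons away on C3a, adds in the plane of the aryne to C7a and so closes the five-membered ring in a 5-exo-dig mode, leaving the carbon–lithium bond at C7 of 7, where the Boc carbonyl chelates it. After recooling, 7 takes bromine from 4, which falls apart to LiBr and tetrachloroethylene. The closest known reaction types are the arynic cyclization of N-metalated 2-(2-halophenyl)ethylamine derivatives to indolines with electrophile capture of the 7-metalated N-Boc-indoline, and the bromination of aryllithiums with 1,2-dibromotetrachloroethane. No stereocentre is formed. The step needs one site of lithiation, one site of amination and an aryl anion that lasts until the quench: the first is secured by fluorine having a single neighbouring C–H, the second by the tether, which can reach only C7a, and the third by a base that leaves no amine N–H behind, an N-substituent with no alkene or allylic hydrogen, and a ceiling of −40 °C that keeps the Boc group on nitrogen.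

**Step 3**
Reactants: 8 tert-butyl 7-bromoindoline-1-carboxylate
Product: 9 7-bromoindoline
Conditions: TFA, CH2Cl2, 0 °C → rt; aq. NaHCO3 work-up
Reagents that add atoms: none
Why: Acidolysis of a tert-butyl carbamate (Boc removal through the tert-butyl cation and decarboxylation) leaves the aryl bromide and the indoline ring untouched and frees N1 for the dehydrogenation.

**Step 4**
Reactants: 9 7-bromoindoline
Product: 10 7-bromo-1H-indole
Conditions: activated MnO2 (10 equiv), CH2Cl2, reflux
Reagents that add atoms: none
Why: Dehydrogenation of an N–H indoline to the indole with activated MnO2 is driven by aromatization of the five-membered ring, tolerates the aryl bromide, and is placed before the last bromination because an indoline would be brominated at C5 and not in the five-membered ring.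

**Step 5**
Reactants: 10 7-bromo-1H-indole; 11 N-bromosuccinimide
Product: 13 2,3,7-tribromo-1H-indole, via 3,7-dibromoindole 12 (not isolated)
Conditions: NBS (2.05 equiv), THF, −78 °C → rt, dark
Reagents that add atoms: N-bromosuccinimide, O=C1CCC(=O)N1Br
Why: Electrophilic aromatic bromination of an indole with NBS takes place first at C3, the most nucleophilic carbon, to give 12 and then at C2, the remaining position of the pyrrole ring, while the benzo ring, deactivated by the C7 bromine, should stay untouched when two equivalents are used at low temperature.

**Compound list**
1 | 2-(2-fluorophenyl)ethan-1-amine | NCCc1ccccc1F | starting material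
2 | di-tert-butyl dicarbonate | CC(C)(C)OC(=O)OC(=O)OC(C)(C)C | starting material
3 | tert-butyl N-[2-(2-fluorophenyl)ethyl]carbamate | CC(C)(C)OC(=O)NCCc1ccccc1F | intermediate
4 | 1,2-dibromo-1,1,2,2-tetrachloroethane | BrC(Cl)(Cl)C(Cl)(Cl)Br | starting material
5 | tert-butyl N-lithio-N-[2-(2-fluoro-3-lithiophenyl)ethyl]carbamate | CC(C)(C)OC(=O)N([Li])CCc1cccc([Li])c1F | intermediate
6 | tert-butyl N-lithio-N-[2-(2,3-didehydrophenyl)ethyl]carbamate (aryne) | CC(C)(C)OC(=O)N([Li])CCC1=CC=CC#C1 | intermediate
7 | tert-butyl 7-lithioindoline-1-carboxylate | CC(C)(C)OC(=O)N1CCc2cccc([Li])c21 | intermediate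
8 | tert-butyl 7-bromoindoline-1-carboxylate | CC(C)(C)OC(=O)N1CCc2cccc(Br)c21 | intermediate
9 | 7-bromoindoline | Brc1cccc2c1NCC2 | intermediate
10 | 7-bromo-1H-indole | Brc1cccc2cc[nH]c12 | intermediate
11 | N-bromosuccinimide | O=C1CCC(=O)N1Br | starting material
12 | 3,7-dibromo-1H-indole | Brc1c[nH]c2c(Br)cccc12 | intermediate
13 | 2,3,7-tribromo-1H-indole | Brc1[nH]c2c(Br)cccc2c1Br | target

**Step count**
Total steps: 5. Longest linear sequence: 5 steps, from 2-(2-fluorophenyl)ethylamine 1 to 13.

**Steps most likely to fail**

Step 2. The C7 carbanion may be lost before the cold quench, either by proton capture from the medium or by migration of the Boc group from N1 to C7 while the mixture is held near −40 °C. Lithiation could also be misdirected to the benzylic CH2 under the influence of the lithium carbamate. In each case the ring or the bromine would be missing. Fallback, from 3 back to 8: the two bonds are made in separate operations. Compound 3 is treated with lithium 2,2,6,6-tetramethylpiperidide (3 equiv) in THF, −78 → 0 °C. Here the amine N–H is wanted, because it protonates C7 as soon as the aryne has been closed by nitrogen, and the product should be tert-butyl indoline-1-carboxylate F1. F1 is then lithiated at C7 under direction of the carbamate (sec-BuLi, TMEDA, Et2O, −78 °C), which gives 7 cold from the start, and the quench with 4 should give 8.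

Step 5. Bromination may run on into the benzo ring or stop at the 3-bromo stage, and the N–H polybromoindole may decompose under the oxidizing conditions. Fallback, from 10 back to 13: the two bromines are introduced by different mechanisms on a protected indole. N-Sulfonylation (NaH, PhSO2Cl, DMF, 0 °C) should give 7-bromo-1-(phenylsulfonyl)indole F2. Deprotonation at C2 with LiN(iPr)2 (THF, −78 °C) leads to 7-bromo-2-lithio-1-(phenylsulfonyl)indole F3, and 4 converts it into 2,7-dibromo-1-(phenylsulfonyl)indole F4. Bromination at C3 with Br2 (CH2Cl2, rt) should give 2,3,7-tribromo-1-(phenylsulfonyl)indole F5. Removal of the sulfonyl group with Bu4NF (THF, reflux) then gives 13.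

Step 4. Dehydrogenation on the MnO2 surface may stall, or material may be lost by adsorption and oxidative coupling, with an indoline whose nitrogen is flanked by bromine. Fallback, from 9 back to 10: halogenation at nitrogen followed by elimination replaces the surface oxidation. Trichloroisocyanuric acid (0.35 equiv) and DBU (2 equiv) in CH2Cl2 at −20 °C → rt should give 7-bromo-1-chloroindoline F6. The base removes HCl from it to give 7-bromo-3H-indole F7, which tautomerizes to 10.

**Further compounds**
F1 | step 2 | tert-butyl indoline-1-carboxylate | CC(C)(C)OC(=O)N1CCc2ccccc21
F2 | step 5 | 7-bromo-1-(phenylsulfonyl)-1H-indole | O=S(=O)(c1ccccc1)n1ccc2cccc(Br)c21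
F3 | step 5 | 7-bromo-2-lithio-1-(phenylsulfonyl)-1H-indole | [Li]c1cc2cccc(Br)c2n1S(=O)(=O)c1ccccc1
F4 | step 5 | 2,7-dibromo-1-(phenylsulfonyl)-1H-indole | O=S(=O)(c1ccccc1)n1c(Br)cc2cccc(Br)c21
F5 | step 5 | 2,3,7-tribromo-1-(phenylsulfonyl)-1H-indole | O=S(=O)(c1ccccc1)n1c(Br)c(Br)c2cccc(Br)c21
F6 | step 4 | 7-bromo-1-chloroindoline | ClN1CCc2cccc(Br)c21
F7 | step 4 | 7-bromo-3H-indole | Brc1cccc2c1N=CC2
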